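The data come from a simulation on assumed constants; scatter was added.

Start from a leftover: how much reagent still stands in the flask at the moment asked about, when 20 % of the two substrates together are converted. Call that moment the mark.

| setting | north-west | south-west | flask |
|---|---|---|---|
| left-handed substrate | 42 mM | 42 mM | 42 mM |
| right-handed substrate | 42 mM | 42 mM | 42 mM |
| reagent | 25.2 mM | 38 mM | 25.2 mM |
| free catalyst | 0.21 mM | 0.21 mM | 0.21 mM |
| remark | the very flask that is asked about, followed so far | run made earlier |  |

| run | time / min | left-handed product / % | left-handed substrate / % |
|---|---|---|---|
| north-west | 2.00 | 8.4 | 40.6 |
| north-west | 3.00 | 12.3 | 40.3 |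
| north-west | 4.00 | 12.7 | 38.2 |
| north-west | 6.00 | 14.8 | 36.7 |
| north-west | 10.0 | 15.3 | 33.5 |
| north-west | 15.0 | 17.4 | 31.4 |
| north-west | 25.0 | 17.6 | 32.2 |
| south-west | 12.0 | 23.4 | 26.2 |
| south-west | 25.0 | 27.5 | 23.8 |
| south-west | 40.0 | 27.8 | 21.6 |
| south-west | 50.0 | 28.3 | 23.1 |
| south-west | 60.0 | 27.9 | 23.0 |
| south-west | 80.0 | 25.7 | 22.9 |

(standard deviation of a reading: 1 percentage point)

- free catalyst is single-handed; left-handed substrate and right-handed substrate are mirror images of each other, charged as a racemate, each of them at the stated concentration
- candidate steps: reagent + free catalyst + left-handed substrate -> free catalyst + left-handed product; reagent + free catalyst + right-handed substrate -> free catalyst + right-handed product; 2 free catalyst -> spent catalyst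
- no earlier run changes the charge of free catalyst; that part of a forecast is a guess

- apparent order in reagent when 20 % of the left-handed substrate and right-handed substrate together are converted (percent change of the rate of making left-handed product for one percent more reagent charged)
- apparent order in free catalyst when 20 % of the left-handed substrate and right-handed substrate together are converted (percent change of the rate of making left-handed product for one percent more free catalyst charged)

Each turn of the catalyst uses one reagent and one substrate of either hand and gives the free catalyst back, while two free catalyst can pair into spent catalyst. Take the rate of making left-handed product as proportional to free catalyst, reagent and left-handed substrate.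

Follow the north-west run, which is this flask so far. At first everything stands near its charge and turnover is quick: left-handed product reads 8.4 % after 2.00 min. At the end it lies flat, from 17.4 % to 17.6 %, with left-handed substrate still at 32.2 %. The south-west plateau over this one reads 1.59, near the ratio of reagent charges, 1.51, so reagent is the limiting reagent.

In between lies the mark, near 4.00 min by the readings. Reckon the reagent there:

used = 20 % × 84.0 mM = 16.8 mM

left = 25.2 mM − 16.8 mM = 8.40 mM

L = 25.2 mM / 8.40 mM = 3.00

Call L, reagent charged over reagent left at the mark, the leverage. One percent more charge adds L percent to what is left there, with substrate at the mark hardly moved. More reagent also reaches the mark sooner, so more free catalyst may be alive there. My own reckoning is therefore a little above L.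

The forecast gives 4.2 for reagent and 1 for free catalyst, and says of its extra: “It also reaches that point with less catalyst-time, adding about 1 to 1.5.” No earlier run changes the catalyst charge, so the forecast's order in free catalyst is a guess.

The flask gives 3.3 and 1.0.

    reagent + free catalyst + left-handed substrate → free catalyst + left-handed product (k = 360 /M²/s)
    reagent + free catalyst + right-handed substrate → free catalyst + right-handed product (k = 180 /M²/s)
    2 free catalyst → spent catalyst (k = 1.30 /M/s)

Run this flask with the step that pairs free catalyst into spent catalyst taken away, and the order in reagent falls from 3.3 to 3.0, which is the leverage 3.00. So the order here is the leverage plus a small term from catalyst death. That pairing adds 0.272 to the order at the mark, which this flask reaches after 4.78 min.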